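1. Last bond made: the phenolic C5–O bond of the hydroxyindole, by palladium-catalysed C–O coupling of a 5-bromoindole precursor with a silanolate as hydroxide surrogate (key step, new method).
2. The four Ar–OMe groups: two C–O bonds by methoxide addition–elimination at the C–Cl carbons of a 2,5-dichloro-3,6-bis(indol-3-yl)-1,4-benzoquinone, two by reductive O-methylation of its carbonyl oxygens, all in one flask.
3. That quinone: 2,5-dichloro-1,4-benzoquinone plus 5-bromoindole, then plus 6-prenylindole, by two acid-promoted conjugate additions, each followed by re-oxidation.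
4. 6-Prenylindole: 6-bromoindole plus prenylboronic acid pinacol ester by α-selective Suzuki–Miyaura coupling.
5. Ring order: no ring is built; both indole bicycles and the six-membered carbocycle are bought intact, and the central ring is aromatised from quinone to tetramethoxybenzene in the fourth step.

Assumption: the target has no stereocentre and its only C=C bond carries two identical methyl groups, so it is achiral and "single enantiomer" is taken to mean the compound exactly as drawn.

Step 1
Reactants: 1 6-bromo-1H-indole; 2 4,4,5,5-tetramethyl-2-(3-methylbut-2-en-1-yl)-1,3,2-dioxaborolane (prenylboronic acid pinacol ester)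
Product: 3 6-(3-methylbut-2-en-1-yl)-1H-indole
Conditions: PdCl2(IPent)(3-chloropyridine) (2 mol %; IPent = 1,3-bis(2,6-di(pentan-3-yl)phenyl)imidazol-2-ylidene), 5 M aq. KOH, THF, 70 °C
Reagents that add atoms: none
Why: Suzuki–Miyaura coupling of an allylboronate, in which the very bulky carbene–palladium catalyst is known to give the α (linear prenyl) isomer from 3,3-disubstituted allylboronates and aqueous KOH tolerates the free N–H; no stereocentre is formed.

Step 2
Reactants: 4 5-bromo-1H-indole; 5 2,5-dichloro-1,4-benzoquinone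
Product: 7 3-(5-bromo-1H-indol-3-yl)-2,5-dichlorocyclohexa-2,5-diene-1,4-dione, via indolyl dichlorohydroquinone 6 (not isolated)
Conditions: conc. HCl (cat.), THF, rt; then DDQ (1.1 equiv), rt
Reagents that add atoms: none
Why: Acid-promoted Friedel–Crafts-type conjugate addition of indole C3 to a free C–H position of the haloquinone gives hydroquinone 6, which cannot take up a second indole until DDQ dehydrogenates it to 7, so mono-addition is clean; no stereocentre is formed.

Step 3
Reactants: 7 3-(5-bromo-1H-indol-3-yl)-2,5-dichlorocyclohexa-2,5-diene-1,4-dione; 3 6-(3-methylbut-2-en-1-yl)-1H-indole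
Product: 9 2-(5-bromo-1H-indol-3-yl)-3,6-dichloro-5-[6-(3-methylbut-2-en-1-yl)-1H-indol-3-yl]cyclohexa-2,5-diene-1,4-dione, via bis(indolyl) dichlorohydroquinone 8 (not isolated)
Conditions: AcOH, THF, rt to 40 °C; then DDQ (1.05 equiv), 0 °C
Reagents that add atoms: none
Why: The same conjugate addition/DDQ re-oxidation; quinone 7 has one C–H position left, para to the first indolyl group, so the regiochemistry is fixed, and acetic acid is mild enough to spare the prenyl alkene.

Step 4
Reactants: 9 2-(5-bromo-1H-indol-3-yl)-3,6-dichloro-5-[6-(3-methylbut-2-en-1-yl)-1H-indol-3-yl]cyclohexa-2,5-diene-1,4-dione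
Product: 12 5-bromo-3-{2,3,5,6-tetramethoxy-4-[6-(3-methylbut-2-en-1-yl)-1H-indol-3-yl]phenyl}-1H-indole, via dimethoxyquinone 10 (not isolated), via dimethoxyhydroquinone 11 (not isolated)
Conditions: NaOMe (2.5 equiv), MeOH/THF, 0 °C to rt; then aq. Na2S2O4, EtOAc (phase cut, solvent switch under Ar); then Me2SO4, K2CO3, acetone, 56 °C
Reagents that add atoms: sodium methoxide, C[O-].[Na+]; dimethyl sulfate, COS(=O)(=O)OC
Why: Methoxide replaces both vinylogous acyl chlorides by addition–elimination (two ring C–O bonds), dithionite reduces quinone 10 to hydroquinone 11, and Williamson O-methylation (classical reductive methylation) forms the other two ethers, K2CO3 being too weak to deprotonate the indole N–H.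

Step 5
Reactants: 12 5-bromo-3-{2,3,5,6-tetramethoxy-4-[6-(3-methylbut-2-en-1-yl)-1H-indol-3-yl]phenyl}-1H-indole
Product: 14 3-{2,3,5,6-tetramethoxy-4-[6-(3-methylbut-2-en-1-yl)-1H-indol-3-yl]phenyl}-1H-indol-5-ol, via aryl trimethylsilyl ether 13 (not isolated)
Conditions: Pd2(dba)3 (2.5 mol %), tBuBrettPhos (10 mol %), KOSiMe3 (3 equiv), 1,4-dioxane, 80 °C, Ar; then aq. NH4Cl
Reagents that add atoms: potassium trimethylsilanolate, C[Si](C)(C)[O-].[K+]
Why: Proposed new method: a Buchwald–Hartwig-type C–O coupling in which potassium trimethylsilanolate acts as an anhydrous, dioxane-soluble hydroxide surrogate; zerovalent palladium inserts into the C5–Br bond, bromide is exchanged for silanolate at palladium, and the bulky biarylphosphine forces C–O reductive elimination to silyl ether 13 (the Pd–O–SiMe3 unit has no hydrogen on the atom next to oxygen, so the β-hydride elimination that causes hydrodebromination with alkoxide surrogates cannot occur); excess silanolate then desilylates 13 to the phenoxide and hexamethyldisiloxane, and the closest known reaction types are the palladium-catalysed hydroxylation of aryl halides with KOH/water and the palladium-catalysed formation of aryl silyl ethers from aryl halides and hindered sodium silanolates, while the use of KOSiMe3 as a traceless hydroxide source on an electron-rich bromoindole with two free N–H groups and a prenyl chain is proposed here as new; no stereocentre is formed.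

Compound list
1 | 6-bromo-1H-indole | Brc1ccc2cc[nH]c2c1 | starting material
2 | 4,4,5,5-tetramethyl-2-(3-methylbut-2-en-1-yl)-1,3,2-dioxaborolane | CC(C)=CCB1OC(C)(C)C(C)(C)O1 | starting material
3 | 6-(3-methylbut-2-en-1-yl)-1H-indole | CC(C)=CCc1ccc2cc[nH]c2c1 | intermediate
4 | 5-bromo-1H-indole | Brc1ccc2[nH]ccc2c1 | starting material
5 | 2,5-dichloro-1,4-benzoquinone | O=C1C=C(Cl)C(=O)C=C1Cl | starting material
6 | 2-(5-bromo-1H-indol-3-yl)-3,6-dichlorobenzene-1,4-diol | Oc1c(Cl)cc(O)c(Cl)c1-c1c[nH]c2ccc(Br)cc12 | intermediate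
7 | 3-(5-bromo-1H-indol-3-yl)-2,5-dichlorocyclohexa-2,5-diene-1,4-dione | O=C1C(Cl)=CC(=O)C(Cl)=C1c1c[nH]c2ccc(Br)cc12 | intermediate
8 | 2-(5-bromo-1H-indol-3-yl)-3,6-dichloro-5-[6-(3-methylbut-2-en-1-yl)-1H-indol-3-yl]benzene-1,4-diol | Oc1c(Cl)c(-c2c[nH]c3cc(CC=C(C)C)ccc23)c(O)c(Cl)c1-c1c[nH]c2ccc(Br)cc12 | intermediate
9 | 2-(5-bromo-1H-indol-3-yl)-3,6-dichloro-5-[6-(3-methylbut-2-en-1-yl)-1H-indol-3-yl]cyclohexa-2,5-diene-1,4-dione | O=C1C(Cl)=C(c2c[nH]c3cc(CC=C(C)C)ccc23)C(=O)C(Cl)=C1c1c[nH]c2ccc(Br)cc12 | intermediate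
10 | 2-(5-bromo-1H-indol-3-yl)-3,6-dimethoxy-5-[6-(3-methylbut-2-en-1-yl)-1H-indol-3-yl]cyclohexa-2,5-diene-1,4-dione | O=C1C(OC)=C(c2c[nH]c3cc(CC=C(C)C)ccc23)C(=O)C(OC)=C1c1c[nH]c2ccc(Br)cc12 | intermediate
11 | 2-(5-bromo-1H-indol-3-yl)-3,6-dimethoxy-5-[6-(3-methylbut-2-en-1-yl)-1H-indol-3-yl]benzene-1,4-diol | Oc1c(OC)c(-c2c[nH]c3cc(CC=C(C)C)ccc23)c(O)c(OC)c1-c1c[nH]c2ccc(Br)cc12 | intermediate
12 | 5-bromo-3-{2,3,5,6-tetramethoxy-4-[6-(3-methylbut-2-en-1-yl)-1H-indol-3-yl]phenyl}-1H-indole | COc1c(OC)c(-c2c[nH]c3cc(CC=C(C)C)ccc23)c(OC)c(OC)c1-c1c[nH]c2ccc(Br)cc12 | intermediate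
13 | 3-{2,3,5,6-tetramethoxy-4-[6-(3-methylbut-2-en-1-yl)-1H-indol-3-yl]phenyl}-5-(trimethylsilyloxy)-1H-indole | COc1c(OC)c(-c2c[nH]c3cc(CC=C(C)C)ccc23)c(OC)c(OC)c1-c1c[nH]c2ccc(O[Si](C)(C)C)cc12 | intermediate
14 | 3-{2,3,5,6-tetramethoxy-4-[6-(3-methylbut-2-en-1-yl)-1H-indol-3-yl]phenyl}-1H-indol-5-ol | COc1c(OC)c(-c2c[nH]c3ccc(O)cc23)c(OC)c(OC)c1-c1c[nH]c2cc(CC=C(C)C)ccc12 | target

Total step count: 5. Longest linear sequence: 4 steps (2, 3, 4, 5 from compounds 4 and 5; equally 1, 3, 4, 5 from compound 1).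

Steps most likely to fail

Step 5 (the new C–O coupling). Risks are slow reductive elimination from the palladium silanolate on this very electron-rich arene, catalyst inhibition by excess silanolate, and competing N-arylation of an indole N–H. The fallback uses known chemistry and makes the C–O bond by way of a C–B bond. It sets out from 12: Miyaura borylation (B2pin2, PdCl2(dppf), KOAc, 1,4-dioxane, 90 °C) gives 3-{2,3,5,6-tetramethoxy-4-[6-(3-methylbut-2-en-1-yl)-1H-indol-3-yl]phenyl}-5-(4,4,5,5-tetramethyl-1,3,2-dioxaborolan-2-yl)-1H-indole F5. Oxidation of the C–B bond with NaBO3·4H2O in THF/water at rt, which leaves the prenyl alkene and both indoles alone, then returns to the route at 14.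

Step 3 (second indole addition). Quinone 7 is hindered and deactivated by the first indolyl group, and the prenyl group has to survive acid and DDQ. The fallback replaces conjugate addition/re-oxidation by base-mediated addition–elimination on a perhalogenated quinone, which needs neither acid nor oxidant. It sets out from 4 and uses 3 from step 1. Compound 4 and tetrabromo-1,4-benzoquinone with Cs2CO3 in MeCN at rt give 2,3,5-tribromo-6-(5-bromo-1H-indol-3-yl)cyclohexa-2,5-diene-1,4-dione F1. A second substitution by 3 under the same conditions, directed para by the donor indolyl group, gives 2,5-dibromo-3-(5-bromo-1H-indol-3-yl)-6-[6-(3-methylbut-2-en-1-yl)-1H-indol-3-yl]cyclohexa-2,5-diene-1,4-dione F2. NaOMe in MeOH/THF displaces the two bromides as in the first stage of step 4, and the route is rejoined at 10.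

Step 4 (three C–O events in one flask). Risks are partial hydrolysis in the methoxide stage, air re-oxidation of 11, and incomplete methylation of the hindered hydroxyls. The fallback drops the methoxide substitution and forms all four methyl ethers by O-alkylation through a purifiable dihydroxyquinone. It sets out from 9: NaOH in aqueous MeOH at reflux gives 2-(5-bromo-1H-indol-3-yl)-3,6-dihydroxy-5-[6-(3-methylbut-2-en-1-yl)-1H-indol-3-yl]cyclohexa-2,5-diene-1,4-dione F3, which is crystallised. Reduction with aqueous Na2S2O4 gives 3-(5-bromo-1H-indol-3-yl)-6-[6-(3-methylbut-2-en-1-yl)-1H-indol-3-yl]benzene-1,2,4,5-tetrol F4, kept under argon and not isolated. Per-O-methylation with Me2SO4 and K2CO3 in acetone at 56 °C returns to the route at 12.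

Further compounds
F1 | step 3 | 2,3,5-tribromo-6-(5-bromo-1H-indol-3-yl)cyclohexa-2,5-diene-1,4-dione | O=C1C(Br)=C(Br)C(=O)C(Br)=C1c1c[nH]c2ccc(Br)cc12
F2 | step 3 | 2,5-dibromo-3-(5-bromo-1H-indol-3-yl)-6-[6-(3-methylbut-2-en-1-yl)-1H-indol-3-yl]cyclohexa-2,5-diene-1,4-dione | O=C1C(Br)=C(c2c[nH]c3cc(CC=C(C)C)ccc23)C(=O)C(Br)=C1c1c[nH]c2ccc(Br)cc12
F3 | step 4 | 2-(5-bromo-1H-indol-3-yl)-3,6-dihydroxy-5-[6-(3-methylbut-2-en-1-yl)-1H-indol-3-yl]cyclohexa-2,5-diene-1,4-dione | O=C1C(O)=C(c2c[nH]c3cc(CC=C(C)C)ccc23)C(=O)C(O)=C1c1c[nH]c2ccc(Br)cc12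
F4 | step 4 | 3-(5-bromo-1H-indol-3-yl)-6-[6-(3-methylbut-2-en-1-yl)-1H-indol-3-yl]benzene-1,2,4,5-tetrol | Oc1c(O)c(-c2c[nH]c3cc(CC=C(C)C)ccc23)c(O)c(O)c1-c1c[nH]c2ccc(Br)cc12
F5 | step 5 | 3-{2,3,5,6-tetramethoxy-4-[6-(3-methylbut-2-en-1-yl)-1H-indol-3-yl]phenyl}-5-(4,4,5,5-tetramethyl-1,3,2-dioxaborolan-2-yl)-1H-indole | COc1c(OC)c(-c2c[nH]c3cc(CC=C(C)C)ccc23)c(OC)c(OC)c1-c1c[nH]c2ccc(B3OC(C)(C)C(C)(C)O3)cc12
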